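## Structural features

The target is a flavanone of the naringenin type: a phloroglucinol-derived benzene ring A fused to a dihydropyranone ring C, with a 4-hydroxyphenyl ring B on C2 and an N-methylpiperidine bonded through its C2 to C6 of ring A, between the 5- and 7-hydroxyls. There are two stereocentres, C2 of ring C (S) and C2 of the piperidine (S). They are not adjacent but separated by ring A, so neither can direct the other and each has to be set independently. The fragile sites are:
- the benzylic C2–O1 ether β to the C4 ketone, which opens to a chalcone in base and ionises in acid once the 4'-oxygen is a free donor;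
- the benzylic C–N bond on the trioxygenated ring, which can ionise in acid, cleave by a retro-Mannich path when an ortho hydroxyl is free, or be hydrogenolysed;
- the electron-rich ring A and the basic amine.

The real difficulty is regiochemical and stereochemical at once: the piperidine must sit at C6 and not at C8, which substitution of a preformed flavanone would not distinguish, and C2 must stay (S) while ring C closes. The key step exploits the fact that, before the C4–C4a bond exists, ring A carries O1 para to the piperidine-bearing carbon C6 and identical benzyloxy groups at C5 and C7. The two carbons ortho to O1 (future C4a and C8) are then constitutionally the same and interchange by rotation about the O1–C8a and C6–piperidine bonds, so closure at either gives only the 6-substituted chromanone. A second feature used is that all three phenolic oxygens can carry hydrogenolysable groups, so the last step can be neutral.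

## Logic of the disconnections

**24 ⇒ 23.** Cut the three O–CH2Ph bonds: the two ether oxygens at C5 and C7 and the carbonate oxygen at C4'. The free triphenol 24 tolerates neither acid nor base well, so it should be released in one neutral hydrogenolysis. A hindered acyl group on the 4'-oxygen would need a separate solvolysis on a sensitive flavanone, so a benzyl carbonate is carried instead; it is equally electron-poor and falls with the benzyl ethers. There is no skeletal change. The demand is that the catalyst cleaves O–benzyl bonds without touching C2–O1, the benzylic C–N bond or the C4 ketone.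

**23 ⇒ 21 (through 22).** Cut C4–C4a. This is the only cut of ring C that turns the C6/C8 question into a symmetry argument. It removes one ring and leaves an open-chain acid whose C2 configuration is already fixed. The demand is that acylation of ring A is faster than ionisation of the benzylic C2–O1 bond, and that the amine stays protonated so that it is neither acylated nor cleaved.

**21 ⇒ 20.** Cut the ester O–C(CH3)3 bond. Hydroxide would expel the aryloxide β to the carboxyl (E1cB), so the acid is unmasked by acid alone. The demand is short, cold exposure to acid.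

**20 ⇒ 12 + 19.** Cut O1–C2. This gives two fragments of similar size, each with one stereocentre. An SN2 etherification with inversion transfers the configuration of 19 to C2. The demands are that 12 has a single free phenol, that inversion is clean and that elimination to the cinnamate is suppressed; the electron-poor carbonate on ring B works against an SN1 leak.

**19 ⇒ 18 ⇒ 14 + 15; 14 ⇒ 13.** Cut the carbinol C–H (ketone reduction), then the aroyl–CH2 bond, then the carbonate O–C(=O) bond. The β-keto ester is the standard substrate for catalyst-controlled reduction. The demand is that the bond-forming step is mild enough to spare the aryl carbonate, which is why a magnesium malonate acylation is used and not a lithium enolate.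

**12 ⇒ 11 ⇒ 9 ⇒ 8.** Cut O–Si, then N–CH3 and N–S (through 10), then the N–C6 bond of the piperidine. The ring nitrogen is closed onto a primary chloride only after the stereocentre is in place. The demand is that no step ionises the electron-rich benzylic C–N bond.

**8 ⇒ 5 + 6 (through 7); 5 ⇒ 3 + 4.** Cut the C2–C3 bond of the future piperidine and the C=N bond. A sulfinyl auxiliary on nitrogen makes the configuration of the piperidine carbon predictable and lets the minor diastereomer be removed before ring closure. The demand is facial control in the addition to a crowded, electron-rich aldimine.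

**3 ⇒ 2 ⇒ 1.** Cut two O–benzyl bonds and one O–Si bond. In 1 the formyl carbon already marks the ring carbon that will bear the piperidine. Hydrogen bonding and crowding set the two ortho hydroxyls apart from the para one, so the symmetric ring is differentiated without any regioselective aromatic substitution. The demand is selective silylation of the para hydroxyl.

## Other disconnections considered

**Alternative 1:** Ring A is cut into a two-carbon and a four-carbon piece at C6–C7, C4a–C5 and C7–C8. Forward, 3-[(4-methoxybenzyl)oxy]cyclobut-2-en-1-one A3 would be heated with tert-butyl (S)-2-{[(triisopropylsilyl)oxy]ethynyl}piperidine-1-carboxylate A2, made from (S)-piperidine-2-carboxylic acid A4. The sequence is electrocyclic opening to a vinylketene, [2+2] addition to the electron-rich alkyne, a second four-electron opening, six-electron closure and tautomerisation, giving tert-butyl (S)-2-[2-hydroxy-4-(4-methoxybenzyloxy)-6-(triisopropylsilyloxy)phenyl]piperidine-1-carboxylate A1.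
- In favour: the piperidine stereocentre comes from the chiral pool, the piperidine lands between two oxygens by connectivity alone, and the conditions are neutral and thermal. On the source of the piperidine configuration and on avoiding selective protection of a symmetric triol this alternative is the better one.
- Against: it builds only ring A, so ring C must still be closed by the chosen key step or an equivalent. The three different oxygen masks in A1 are more differentiation than the later symmetry needs. Carbamate, 4-methoxybenzyl ether and silyl ether would not survive an acidic cycloacylation and would have to be exchanged, and the carbamate must still become N-methyl. A2 needs ynolate chemistry next to an epimerisable α-amino centre, and A3 is a sensitive partner.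
- Comparison: on structure both plans use the same local symmetry of ring A. On mechanism the pericyclic cascade is milder than an auxiliary-controlled Grignard addition. On step economy it is expected to be longer, because both partners take several steps and the protecting groups must be swapped before ring C can be made.

**Alternative 2:** Ring C is cut at C2–C3. Forward, the diazoketone tert-butyl (S)-2-{3-(2-diazoacetyl)-2,6-bis[(tert-butyldimethylsilyl)oxy]-4-({4-[(tert-butyldimethylsilyl)oxy]benzyl}oxy)phenyl}piperidine-1-carboxylate A6 would lose nitrogen at a chiral dirhodium tetracarboxylate. The carbenoid at C3 would insert into the benzylic C–H bond next to O1 to give tert-butyl (S)-2-{(S)-5,7-bis(tert-butyldimethylsilyloxy)-2-[4-(tert-butyldimethylsilyloxy)phenyl]-4-oxochroman-6-yl}piperidine-1-carboxylate A5.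
- In favour: C2 is created catalytically in the ring-closing step, O1–C2 comes from a simple O-benzylation instead of a stereospecific etherification, and no acid ever meets the benzylic ether. On these points it is the better plan in principle. The acylation site on ring A is fixed by the same symmetry, so it is the equal of the chosen plan on regiochemistry, and a single global desilylation matches the single hydrogenolysis of the chosen endgame.
- Against: the ether oxygen lies five atoms from the carbenoid carbon, so formation of a five-membered oxonium ylide followed by a Stevens shift of the benzyl group competes directly with the six-membered C–H insertion. Addition to the electron-rich benzyl ring is a further competitor. The diazoketone has to be made from a hindered 2,6-dioxygenated benzoyl derivative, silyl ethers flanking the carbonyl are labile, and the carbamate again has to be turned into N-methyl.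
- Comparison: mechanistically the chosen Friedel–Crafts closure has one predictable competitor (ionisation), whereas the carbenoid has several. Step count is expected to be similar.

**Alternative 3:** Ring A is cut at C5–C6. Forward, base would convert the side-chain ketone of methyl (S)-2-[4-(benzyloxy)phenyl]-6-{3-[(S)-1-(tert-butoxycarbonyl)piperidin-2-yl]-2-oxopropyl}-4-oxo-3,4-dihydro-2H-pyran-5-carboxylate A8 into its dienolate. C6 would attack the ester carbonyl (C5), and aromatisation would give tert-butyl (S)-2-{(S)-2-[4-(benzyloxy)phenyl]-5,7-dihydroxy-4-oxochroman-6-yl}piperidine-1-carboxylate A7.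
- In favour: the closure is biomimetic, the 6- versus 8-position is fixed by connectivity (equal to the chosen plan), and the 5- and 7-hydroxyls appear unprotected, so on protecting-group economy for ring A it is the better plan.
- Against: the enolate needed at C6 is β to the carbamate nitrogen and can open the piperidine by E1cB, destroying that stereocentre. The C8 methylene is the more acidic site. C2 sits in a β-alkoxy enone and then in a free 5,7-dihydroxyflavanone, both of which can open in base and racemise. A8 itself is a long synthesis, and the nitrogen would later have to be methylated in the presence of a free phloroglucinol ring.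
- Comparison: on structure it is elegant. On mechanism it exposes both stereocentres to base, where the chosen plan uses only acid and neutral conditions around them. On step economy it is expected to be longer despite a short endgame.

Key step: step 13

Assumption: intermediates carrying the basic nitrogen are named and listed as free bases; 21 is in practice carried into step 13 as its trifluoroacetate salt.

## Route

Step 1
Reactants: 1 2,4,6-trihydroxybenzaldehyde
Product: 2 2,6-dihydroxy-4-[(triisopropylsilyl)oxy]benzaldehyde
Conditions: iPr3SiCl (1.05 equiv), imidazole, DMF, 0 °C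
Reagents that add atoms: chlorotriisopropylsilane, CC(C)[Si](Cl)(C(C)C)C(C)C
Why: Silylation of a phenol; the two ortho hydroxyls are hydrogen-bonded to and crowded by the formyl group, so the bulky silyl chloride should take the more acidic, unhindered para hydroxyl, as is standard for 2,4-dihydroxybenzaldehydes.

Step 2
Reactants: 2 2,6-dihydroxy-4-[(triisopropylsilyl)oxy]benzaldehyde
Product: 3 2,6-bis(benzyloxy)-4-[(triisopropylsilyl)oxy]benzaldehyde
Conditions: BnBr (2.4 equiv), K2CO3, DMF, rt
Reagents that add atoms: benzyl bromide, BrCc1ccccc1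
Why: Williamson ether synthesis on the two chelated phenols; the triisopropylsilyl ether is chosen because its bulk should resist attack by carbonate or phenoxide at room temperature.

Step 3
Reactants: 3 2,6-bis(benzyloxy)-4-[(triisopropylsilyl)oxy]benzaldehyde; 4 (R)-2-methylpropane-2-sulfinamide
Product: 5 (R,E)-N-{2,6-bis(benzyloxy)-4-[(triisopropylsilyl)oxy]benzylidene}-2-methylpropane-2-sulfinamide
Conditions: Ti(OEt)4 (2 equiv), THF, 65 °C
Reagents that add atoms: none
Why: Lewis-acid-mediated condensation of an aldehyde with a sulfinamide; Ti(OEt)4 activates the hindered, electron-rich aldehyde and takes up the water, and only the E aldimine is expected.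

Step 4
Reactants: 5 (R,E)-N-{2,6-bis(benzyloxy)-4-[(triisopropylsilyl)oxy]benzylidene}-2-methylpropane-2-sulfinamide; 6 1-bromo-4-chlorobutane
Product: 8 (R)-N-[(S)-1-{2,6-bis(benzyloxy)-4-[(triisopropylsilyl)oxy]phenyl}-5-chloropentyl]-2-methylpropane-2-sulfinamide, via 4-chlorobutylmagnesium bromide 7 (not isolated)
Conditions: 6, Mg, THF, rt; then 5, CH2Cl2, −48 → −20 °C; H2O
Reagents that add atoms: none
Why: Grignard addition to an N-sulfinyl aldimine; in a non-coordinating solvent magnesium is bound to the sulfinyl oxygen in a six-membered chair with tert-butyl equatorial, which delivers the alkyl group to the Si face of the (R)-sulfinyl imine and sets the new carbon as (S). Magnesium inserts only into the C–Br bond of 6, and the minor diastereomer is removed at this stage by chromatography or crystallisation.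

Step 5
Reactants: 8 (R)-N-[(S)-1-{2,6-bis(benzyloxy)-4-[(triisopropylsilyl)oxy]phenyl}-5-chloropentyl]-2-methylpropane-2-sulfinamide
Product: 9 (S)-2-{2,6-bis(benzyloxy)-4-[(triisopropylsilyl)oxy]phenyl}-1-[(R)-tert-butylsulfinyl]piperidine
Conditions: KN(SiMe3)2 (1.2 equiv), THF, 0 °C → rt
Reagents that add atoms: none
Why: Intramolecular N-alkylation (6-exo-tet) of the sulfinamide anion by the primary chloride; the stereocentre is not involved and the non-nucleophilic base leaves the aryl silyl ether alone.

Step 6
Reactants: 9 (S)-2-{2,6-bis(benzyloxy)-4-[(triisopropylsilyl)oxy]phenyl}-1-[(R)-tert-butylsulfinyl]piperidine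
Product: 11 (S)-2-{2,6-bis(benzyloxy)-4-[(triisopropylsilyl)oxy]phenyl}-1-methylpiperidine, via free piperidine 10 (not isolated)
Conditions: HCl (4 M in dioxane), MeOH, 0 °C; evaporate; then aq. HCHO, NaBH(OAc)3, NaOAc, ClCH2CH2Cl, rt
Reagents that add atoms: formaldehyde, C=O
Why: Acid methanolysis of the N–S bond followed by reductive amination with formaldehyde; at 0 °C attack of methanol at sulfur should be faster than ionisation of the electron-rich benzylic C–N bond, and the phenol is still silylated, so the nucleophilic ring cannot enter a Mannich reaction with the iminium ion.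

Step 7
Reactants: 11 (S)-2-{2,6-bis(benzyloxy)-4-[(triisopropylsilyl)oxy]phenyl}-1-methylpiperidine
Product: 12 (S)-3,5-bis(benzyloxy)-4-(1-methylpiperidin-2-yl)phenol
Conditions: Bu4NF (1.1 equiv), THF, 0 °C; pH 7 buffer
Reagents that add atoms: none
Why: Fluoride cleavage of the aryl silyl ether; benzyl ethers and the tertiary amine are inert, and 12 now has one free phenol, para to the piperidine.

Step 8
Reactants: 13 4-hydroxybenzoic acid
Product: 14 4-{[(benzyloxy)carbonyl]oxy}benzoic acid
Conditions: BnOCOCl (1.1 equiv), aq. NaOH, 0 °C; then HCl to pH 2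
Reagents that add atoms: benzyl chloroformate, O=C(Cl)OCc1ccccc1
Why: Schotten–Baumann acylation of the phenoxide; any mixed anhydride formed at the carboxylate hydrolyses back, and the aryl benzyl carbonate is an established hydrogenolysable protecting group for this acid.

Step 9
Reactants: 14 4-{[(benzyloxy)carbonyl]oxy}benzoic acid; 15 potassium 3-(tert-butoxy)-3-oxopropanoate
Product: 18 tert-butyl 3-(4-{[(benzyloxy)carbonyl]oxy}phenyl)-3-oxopropanoate, via acid chloride 16 (not isolated), via acylmalonate half ester 17 (not isolated)
Conditions: (COCl)2, DMF (cat.), CH2Cl2, 0 °C → rt; evaporate; then 15, MgCl2, Et3N, MeCN, 0 °C → rt; aq. HCl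
Reagents that add atoms: none
Why: C-acylation of the magnesium enolate of a malonate half ester by an acid chloride, followed by decarboxylation on acidification (a Claisen-type β-keto ester synthesis); the soft magnesium enolate and triethylamine should leave the aryl carbonate untouched, which a lithium ester enolate might not.

Step 10
Reactants: 18 tert-butyl 3-(4-{[(benzyloxy)carbonyl]oxy}phenyl)-3-oxopropanoate
Product: 19 tert-butyl (R)-3-(4-{[(benzyloxy)carbonyl]oxy}phenyl)-3-hydroxypropanoate
Conditions: H2 (50 atm), RuCl2[(S)-BINAP] (1 mol%), EtOH, 50 °C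
Reagents that add atoms: none
Why: Noyori asymmetric hydrogenation of a β-keto ester; the substrate chelates ruthenium through ketone and ester oxygens and the diphosphine fixes the face of hydride delivery. The (S)-ligand is expected to give the (R)-carbinol here, the descriptor being opposite to that of alkyl β-keto esters only because aryl outranks the CH2CO2R group. The homogeneous catalyst does not hydrogenolyse the benzyl carbonate.

Step 11
Reactants: 12 (S)-3,5-bis(benzyloxy)-4-(1-methylpiperidin-2-yl)phenol; 19 tert-butyl (R)-3-(4-{[(benzyloxy)carbonyl]oxy}phenyl)-3-hydroxypropanoate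
Product: 20 tert-butyl (S)-3-{3,5-bis(benzyloxy)-4-[(S)-1-methylpiperidin-2-yl]phenoxy}-3-(4-{[(benzyloxy)carbonyl]oxy}phenyl)propanoate
Conditions: PPh3, DIAD (1.5 equiv each), toluene, 0 °C → rt
Reagents that add atoms: none
Why: Mitsunobu etherification of a phenol with a secondary benzylic alcohol; SN2 displacement of the oxyphosphonium group inverts the carbinol carbon, (R) to (S), and so sets C2. The electron-poor carbonate on the aryl ring disfavours an SN1 leak, and the O1–C2 bond is formed on the only free phenol of 12.

Step 12
Reactants: 20 tert-butyl (S)-3-{3,5-bis(benzyloxy)-4-[(S)-1-methylpiperidin-2-yl]phenoxy}-3-(4-{[(benzyloxy)carbonyl]oxy}phenyl)propanoate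
Product: 21 (S)-3-{3,5-bis(benzyloxy)-4-[(S)-1-methylpiperidin-2-yl]phenoxy}-3-(4-{[(benzyloxy)carbonyl]oxy}phenyl)propanoic acid
Conditions: CF3CO2H/CH2Cl2 (1:4), 0 °C → rt; evaporate, azeotrope with toluene
Reagents that add atoms: none
Why: Acidolysis of a tert-butyl ester by alkyl–oxygen cleavage, which avoids hydroxide and the E1cB loss of the β-aryloxide. Benzyl ethers and the benzyl carbonate tolerate cold dilute trifluoroacetic acid, the free ring carbons are each flanked by two alkoxy groups and so are poor acceptors for the tert-butyl cation, and the acid is obtained as the ammonium trifluoroacetate.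

Step 13
Reactants: 21 (S)-3-{3,5-bis(benzyloxy)-4-[(S)-1-methylpiperidin-2-yl]phenoxy}-3-(4-{[(benzyloxy)carbonyl]oxy}phenyl)propanoic acid
Product: 23 (S)-5,7-bis(benzyloxy)-2-(4-{[(benzyloxy)carbonyl]oxy}phenyl)-6-[(S)-1-methylpiperidin-2-yl]chroman-4-one, via mixed trifluoroacetic anhydride 22 (not isolated)
Conditions: (CF3CO)2O (3 equiv), CH2Cl2, 0 °C → rt; then aq. NaHCO3
Reagents that add atoms: none
Why: The acid is converted by (CF3CO)2O into the mixed anhydride 22, whose acyl carbon (or the acylium ion derived from it) is attacked by the ring A carbon ortho to the ether oxygen; loss of a proton rearomatises the ring, the closest known reaction type being the Friedel–Crafts cycloacylation of 3-aryloxypropanoic acids to chroman-4-ones. Ring C closes as a six-membered ring in a 6-exo-trig mode (6-exo-dig if the free acylium ion is the electrophile), with the new C4–C4a bond in the ring and the carbonyl oxygen outside it. No stereocentre is created; C2 and the piperidine carbon are carried through, so the (S) configuration fixed in step 11 only has to survive. The attacked carbon is ortho to O1, ortho to one benzyloxy group and para to the other, which should make it nucleophilic enough for the mild mixed anhydride even with an ammonium group meta to it. Regioselectivity does not arise, because the two carbons ortho to O1 interchange by rotation about the O1–C8a and C6–piperidine bonds and lead to the same 6-substituted chromanone. The selectivity that matters is acylation versus ionisation of the benzylic C2–O1 bond; the carbonate on ring B and the β-acyl group both destabilise a cation at C2, and no acid stronger than the medium is present. The amine stays protonated as its trifluoroacetate, which keeps it from N-acylation and from the C–N cleavage that an acylammonium ion on so electron-rich a benzylic carbon would invite.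

Step 14
Reactants: 23 (S)-5,7-bis(benzyloxy)-2-(4-{[(benzyloxy)carbonyl]oxy}phenyl)-6-[(S)-1-methylpiperidin-2-yl]chroman-4-one
Product: 24 (S)-5,7-dihydroxy-2-(4-hydroxyphenyl)-6-[(S)-1-methylpiperidin-2-yl]chroman-4-one
Conditions: H2 (1 atm), Pd/C (10%), AcOH (1 equiv), EtOAc–MeOH, rt
Reagents that add atoms: none
Why: Catalytic hydrogenolysis of two aryl benzyl ethers and one aryl benzyl carbonate (the latter losing CO2); all three phenols are released in one neutral operation. One equivalent of acetic acid keeps the amine from slowing the catalyst, and the hindered benzylic C–N bond, the C2–O1 bond and the chelated ketone should react more slowly than the O–benzyl bonds at one atmosphere.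

## Compound list

1 | 2,4,6-trihydroxybenzaldehyde | O=Cc1c(O)cc(O)cc1O | starting material
2 | 2,6-dihydroxy-4-[(triisopropylsilyl)oxy]benzaldehyde | O=Cc1c(O)cc(O[Si](C(C)C)(C(C)C)C(C)C)cc1O | intermediate
3 | 2,6-bis(benzyloxy)-4-[(triisopropylsilyl)oxy]benzaldehyde | O=Cc1c(OCc2ccccc2)cc(O[Si](C(C)C)(C(C)C)C(C)C)cc1OCc1ccccc1 | intermediate
4 | (R)-2-methylpropane-2-sulfinamide | CC(C)(C)[S@@](=O)N | starting material
5 | (R,E)-N-{2,6-bis(benzyloxy)-4-[(triisopropylsilyl)oxy]benzylidene}-2-methylpropane-2-sulfinamide | CC(C)(C)[S@@](=O)/N=C/c1c(OCc2ccccc2)cc(O[Si](C(C)C)(C(C)C)C(C)C)cc1OCc1ccccc1 | intermediate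
6 | 1-bromo-4-chlorobutane | ClCCCCBr | starting material
7 | 4-chlorobutylmagnesium bromide | ClCCCC[Mg]Br | intermediate (not isolated)
8 | (R)-N-[(S)-1-{2,6-bis(benzyloxy)-4-[(triisopropylsilyl)oxy]phenyl}-5-chloropentyl]-2-methylpropane-2-sulfinamide | CC(C)(C)[S@@](=O)N[C@@H](CCCCCl)c1c(OCc2ccccc2)cc(O[Si](C(C)C)(C(C)C)C(C)C)cc1OCc1ccccc1 | intermediate
9 | (S)-2-{2,6-bis(benzyloxy)-4-[(triisopropylsilyl)oxy]phenyl}-1-[(R)-tert-butylsulfinyl]piperidine | CC(C)(C)[S@@](=O)N1CCCC[C@H]1c1c(OCc2ccccc2)cc(O[Si](C(C)C)(C(C)C)C(C)C)cc1OCc1ccccc1 | intermediate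
10 | (S)-2-{2,6-bis(benzyloxy)-4-[(triisopropylsilyl)oxy]phenyl}piperidine | N1CCCC[C@H]1c1c(OCc2ccccc2)cc(O[Si](C(C)C)(C(C)C)C(C)C)cc1OCc1ccccc1 | intermediate (not isolated)
11 | (S)-2-{2,6-bis(benzyloxy)-4-[(triisopropylsilyl)oxy]phenyl}-1-methylpiperidine | CN1CCCC[C@H]1c1c(OCc2ccccc2)cc(O[Si](C(C)C)(C(C)C)C(C)C)cc1OCc1ccccc1 | intermediate
12 | (S)-3,5-bis(benzyloxy)-4-(1-methylpiperidin-2-yl)phenol | CN1CCCC[C@H]1c1c(OCc2ccccc2)cc(O)cc1OCc1ccccc1 | intermediate
13 | 4-hydroxybenzoic acid | O=C(O)c1ccc(O)cc1 | starting material
14 | 4-{[(benzyloxy)carbonyl]oxy}benzoic acid | O=C(O)c1ccc(OC(=O)OCc2ccccc2)cc1 | intermediate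
15 | potassium 3-(tert-butoxy)-3-oxopropanoate | CC(C)(C)OC(=O)CC(=O)[O-].[K+] | starting material
16 | 4-{[(benzyloxy)carbonyl]oxy}benzoyl chloride | O=C(Cl)c1ccc(OC(=O)OCc2ccccc2)cc1 | intermediate (not isolated)
17 | 2-(4-{[(benzyloxy)carbonyl]oxy}benzoyl)-3-(tert-butoxy)-3-oxopropanoic acid (magnesium chelate in the flask) | CC(C)(C)OC(=O)C(C(=O)O)C(=O)c1ccc(OC(=O)OCc2ccccc2)cc1 | intermediate (not isolated)
18 | tert-butyl 3-(4-{[(benzyloxy)carbonyl]oxy}phenyl)-3-oxopropanoate | CC(C)(C)OC(=O)CC(=O)c1ccc(OC(=O)OCc2ccccc2)cc1 | intermediate
19 | tert-butyl (R)-3-(4-{[(benzyloxy)carbonyl]oxy}phenyl)-3-hydroxypropanoate | CC(C)(C)OC(=O)C[C@@H](O)c1ccc(OC(=O)OCc2ccccc2)cc1 | intermediate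
20 | tert-butyl (S)-3-{3,5-bis(benzyloxy)-4-[(S)-1-methylpiperidin-2-yl]phenoxy}-3-(4-{[(benzyloxy)carbonyl]oxy}phenyl)propanoate | CN1CCCC[C@H]1c1c(OCc2ccccc2)cc(O[C@@H](CC(=O)OC(C)(C)C)c2ccc(OC(=O)OCc3ccccc3)cc2)cc1OCc1ccccc1 | intermediate
21 | (S)-3-{3,5-bis(benzyloxy)-4-[(S)-1-methylpiperidin-2-yl]phenoxy}-3-(4-{[(benzyloxy)carbonyl]oxy}phenyl)propanoic acid | CN1CCCC[C@H]1c1c(OCc2ccccc2)cc(O[C@@H](CC(=O)O)c2ccc(OC(=O)OCc3ccccc3)cc2)cc1OCc1ccccc1 | intermediate
22 | (S)-3-{3,5-bis(benzyloxy)-4-[(S)-1-methylpiperidin-2-yl]phenoxy}-3-(4-{[(benzyloxy)carbonyl]oxy}phenyl)propanoic trifluoroacetic anhydride | CN1CCCC[C@H]1c1c(OCc2ccccc2)cc(O[C@@H](CC(=O)OC(=O)C(F)(F)F)c2ccc(OC(=O)OCc3ccccc3)cc2)cc1OCc1ccccc1 | intermediate (not isolated)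
23 | (S)-5,7-bis(benzyloxy)-2-(4-{[(benzyloxy)carbonyl]oxy}phenyl)-6-[(S)-1-methylpiperidin-2-yl]chroman-4-one | CN1CCCC[C@H]1c1c(OCc3ccccc3)cc2c(c1OCc1ccccc1)C(=O)C[C@@H](c1ccc(OC(=O)OCc3ccccc3)cc1)O2 | intermediate
24 | (S)-5,7-dihydroxy-2-(4-hydroxyphenyl)-6-[(S)-1-methylpiperidin-2-yl]chroman-4-one | CN1CCCC[C@H]1c1c(O)cc2c(c1O)C(=O)C[C@@H](c1ccc(O)cc1)O2 | target

## Step count and least certain steps

Total step count: 14. Longest linear sequence: 11 steps (steps 1–7, then 11–14).

**Step 13 (key step).** The likely failure is erosion of configuration at C2, or loss of the ether altogether, if ionisation of the benzylic C2–O1 bond in the acidic medium competes with acylation. A second risk is N-acylation followed by C–N cleavage if the amine is not kept protonated. Any C2 epimer formed would be a diastereomer of 23 and therefore separable.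

Fallback, setting out from 12 and returning at 24: ring C is built without an acid-exposed benzylic ether, and C2 is set by a catalyst.
- Phenol 12 is C-acetylated ortho to the hydroxyl with acetic anhydride and BF3·OEt2 (the two ortho carbons are equivalent), giving 1-{2,4-bis(benzyloxy)-6-hydroxy-3-[(S)-1-methylpiperidin-2-yl]phenyl}ethan-1-one F1.
- N,N-Dimethylformamide dimethyl acetal gives the enaminone (E)-1-{2,4-bis(benzyloxy)-6-hydroxy-3-[(S)-1-methylpiperidin-2-yl]phenyl}-3-(dimethylamino)prop-2-en-1-one F2.
- Acid closes F2 to 5,7-bis(benzyloxy)-6-[(S)-1-methylpiperidin-2-yl]-4H-chromen-4-one F3.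
- Asymmetric conjugate addition of 4-(benzyloxy)phenylboronic acid to the chromone, with Pd(OCOCF3)2 and a chiral pyridine–oxazoline ligand or a rhodium–chiral diene complex, gives (S)-5,7-bis(benzyloxy)-2-[4-(benzyloxy)phenyl]-6-[(S)-1-methylpiperidin-2-yl]chroman-4-one F4. The ligand enantiomer is chosen for the (S) configuration at C2.
- Hydrogenolysis of F4 under the conditions of step 14 gives 24.

**Step 4.** The likely failure is poor facial selectivity, because an ortho benzyloxy oxygen can compete with the sulfinyl oxygen for magnesium and the di-ortho-substituted imine is slow to react. Reduction of the imine by β-hydride transfer is a second risk.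

Fallback, setting out from 3 (with 7) and returning at 10:
- Addition of 7 to aldehyde 3 gives 1-{2,6-bis(benzyloxy)-4-[(triisopropylsilyl)oxy]phenyl}-5-chloropentan-1-ol F5.
- MnO2 oxidises it to 1-{2,6-bis(benzyloxy)-4-[(triisopropylsilyl)oxy]phenyl}-5-chloropentan-1-one F6.
- NaN3 in DMF gives 5-azido-1-{2,6-bis(benzyloxy)-4-[(triisopropylsilyl)oxy]phenyl}pentan-1-one F7.
- PPh3 (Staudinger reaction, then intramolecular aza-Wittig closure) gives 6-{2,6-bis(benzyloxy)-4-[(triisopropylsilyl)oxy]phenyl}-2,3,4,5-tetrahydropyridine F8.
- Asymmetric reduction of this cyclic imine, by hydrogenation with [Ir(cod)Cl]2 and a chiral diphosphine or with an imine reductase, gives 10, which is methylated as in step 6.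

**Step 11.** The likely failure is β-elimination of the activated β-hydroxy ester to the cinnamate, possibly promoted by the basic nitrogen of 12, together with partial loss of inversion through an SN1 path.

Fallback, setting out from 12 and returning at 21: an alcohol that cannot undergo E1cB is used.
- 4-Hydroxybenzaldehyde and benzyl chloroformate give 4-formylphenyl benzyl carbonate F9.
- Catalytic asymmetric Keck allylation (allyltributylstannane, Ti(OiPr)4 and the BINOL enantiomer that gives the (R)-carbinol, (R)-BINOL on the usual model) gives (R)-1-(4-{[(benzyloxy)carbonyl]oxy}phenyl)but-3-en-1-ol F10.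
- Mitsunobu reaction of F10 with 12 gives benzyl 4-[(S)-1-{3,5-bis(benzyloxy)-4-[(S)-1-methylpiperidin-2-yl]phenoxy}but-3-en-1-yl]phenyl carbonate F11.
- Oxidative cleavage of the alkene (OsO4 cat., NaIO4, 2,6-lutidine) gives (S)-3-{3,5-bis(benzyloxy)-4-[(S)-1-methylpiperidin-2-yl]phenoxy}-3-(4-{[(benzyloxy)carbonyl]oxy}phenyl)propanal F12.
- Pinnick oxidation (NaClO2, NaH2PO4, 2-methylbut-2-ene) gives 21.

**Step 14.** The likely failure is over-reduction, by hydrogenolysis of the C2–O1 bond to a dihydrochalcone or of the benzylic C–N bond. The opposite failure is stalled debenzylation through binding of the amine to the catalyst.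

Fallback, setting out from 23 and returning at 24: non-reductive dealkylation with BCl3 and pentamethylbenzene in CH2Cl2 at −78 → 0 °C. The three benzyl groups are transferred to the arene scavenger, the carbonate residue is lost as CO2 on methanolic work-up, and 24 is obtained directly. No new intermediate is formed.

Further compounds

F1 | step 13 | 1-{2,4-bis(benzyloxy)-6-hydroxy-3-[(S)-1-methylpiperidin-2-yl]phenyl}ethan-1-one | CC(=O)c1c(O)cc(OCc2ccccc2)c([C@@H]2CCCCN2C)c1OCc1ccccc1
F2 | step 13 | (E)-1-{2,4-bis(benzyloxy)-6-hydroxy-3-[(S)-1-methylpiperidin-2-yl]phenyl}-3-(dimethylamino)prop-2-en-1-one | CN(C)/C=C/C(=O)c1c(O)cc(OCc2ccccc2)c([C@@H]2CCCCN2C)c1OCc1ccccc1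
F3 | step 13 | 5,7-bis(benzyloxy)-6-[(S)-1-methylpiperidin-2-yl]-4H-chromen-4-one | CN1CCCC[C@H]1c1c(OCc2ccccc2)cc2occc(=O)c2c1OCc1ccccc1
F4 | step 13 | (S)-5,7-bis(benzyloxy)-2-[4-(benzyloxy)phenyl]-6-[(S)-1-methylpiperidin-2-yl]chroman-4-one | CN1CCCC[C@H]1c1c(OCc3ccccc3)cc2c(c1OCc1ccccc1)C(=O)C[C@@H](c1ccc(OCc3ccccc3)cc1)O2
F5 | step 4 | 1-{2,6-bis(benzyloxy)-4-[(triisopropylsilyl)oxy]phenyl}-5-chloropentan-1-ol | OC(CCCCCl)c1c(OCc2ccccc2)cc(O[Si](C(C)C)(C(C)C)C(C)C)cc1OCc1ccccc1
F6 | step 4 | 1-{2,6-bis(benzyloxy)-4-[(triisopropylsilyl)oxy]phenyl}-5-chloropentan-1-one | O=C(CCCCCl)c1c(OCc2ccccc2)cc(O[Si](C(C)C)(C(C)C)C(C)C)cc1OCc1ccccc1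
F7 | step 4 | 5-azido-1-{2,6-bis(benzyloxy)-4-[(triisopropylsilyl)oxy]phenyl}pentan-1-one | [N-]=[N+]=NCCCCC(=O)c1c(OCc2ccccc2)cc(O[Si](C(C)C)(C(C)C)C(C)C)cc1OCc1ccccc1
F8 | step 4 | 6-{2,6-bis(benzyloxy)-4-[(triisopropylsilyl)oxy]phenyl}-2,3,4,5-tetrahydropyridine | C1CCC(=NC1)c1c(OCc2ccccc2)cc(O[Si](C(C)C)(C(C)C)C(C)C)cc1OCc1ccccc1
F9 | step 11 | 4-formylphenyl benzyl carbonate | O=Cc1ccc(OC(=O)OCc2ccccc2)cc1
F10 | step 11 | (R)-1-(4-{[(benzyloxy)carbonyl]oxy}phenyl)but-3-en-1-ol | C=CC[C@@H](O)c1ccc(OC(=O)OCc2ccccc2)cc1
F11 | step 11 | benzyl 4-[(S)-1-{3,5-bis(benzyloxy)-4-[(S)-1-methylpiperidin-2-yl]phenoxy}but-3-en-1-yl]phenyl carbonate | CN1CCCC[C@H]1c1c(OCc2ccccc2)cc(O[C@@H](CC=C)c2ccc(OC(=O)OCc3ccccc3)cc2)cc1OCc1ccccc1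
F12 | step 11 | (S)-3-{3,5-bis(benzyloxy)-4-[(S)-1-methylpiperidin-2-yl]phenoxy}-3-(4-{[(benzyloxy)carbonyl]oxy}phenyl)propanal | CN1CCCC[C@H]1c1c(OCc2ccccc2)cc(O[C@@H](CC=O)c2ccc(OC(=O)OCc3ccccc3)cc2)cc1OCc1ccccc1
F0 | step 14 | none | none
A1 | alternative 1 | tert-butyl (S)-2-[2-hydroxy-4-(4-methoxybenzyloxy)-6-(triisopropylsilyloxy)phenyl]piperidine-1-carboxylate | CC(C)(C)OC(=O)N1CCCC[C@H]1c1c(O[Si](C(C)C)(C(C)C)C(C)C)cc(OCc2ccc(OC)cc2)cc1O
A2 | alternative 1 | tert-butyl (S)-2-{[(triisopropylsilyl)oxy]ethynyl}piperidine-1-carboxylate | CC(C)(C)OC(=O)N1CCCC[C@H]1C#CO[Si](C(C)C)(C(C)C)C(C)C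
A3 | alternative 1 | 3-[(4-methoxybenzyl)oxy]cyclobut-2-en-1-one | COc1ccc(COC2=CC(=O)C2)cc1
A4 | alternative 1 | (S)-piperidine-2-carboxylic acid | OC(=O)[C@@H]1CCCCN1
A5 | alternative 2 | tert-butyl (S)-2-{(S)-5,7-bis(tert-butyldimethylsilyloxy)-2-[4-(tert-butyldimethylsilyloxy)phenyl]-4-oxochroman-6-yl}piperidine-1-carboxylate | CC(C)(C)OC(=O)N1CCCC[C@H]1c1c(O[Si](C)(C)C(C)(C)C)cc2c(c1O[Si](C)(C)C(C)(C)C)C(=O)C[C@@H](c1ccc(O[Si](C)(C)C(C)(C)C)cc1)O2
A6 | alternative 2 | tert-butyl (S)-2-{3-(2-diazoacetyl)-2,6-bis[(tert-butyldimethylsilyl)oxy]-4-({4-[(tert-butyldimethylsilyl)oxy]benzyl}oxy)phenyl}piperidine-1-carboxylate | CC(C)(C)OC(=O)N1CCCC[C@H]1c1c(O[Si](C)(C)C(C)(C)C)cc(OCc2ccc(O[Si](C)(C)C(C)(C)C)cc2)c(C(=O)C=[N+]=[N-])c1O[Si](C)(C)C(C)(C)C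
A7 | alternative 3 | tert-butyl (S)-2-{(S)-2-[4-(benzyloxy)phenyl]-5,7-dihydroxy-4-oxochroman-6-yl}piperidine-1-carboxylate | CC(C)(C)OC(=O)N1CCCC[C@H]1c1c(O)cc2c(c1O)C(=O)C[C@@H](c1ccc(OCc3ccccc3)cc1)O2
A8 | alternative 3 | methyl (S)-2-[4-(benzyloxy)phenyl]-6-{3-[(S)-1-(tert-butoxycarbonyl)piperidin-2-yl]-2-oxopropyl}-4-oxo-3,4-dihydro-2H-pyran-5-carboxylate | COC(=O)C1=C(CC(=O)C[C@@H]2CCCCN2C(=O)OC(C)(C)C)O[C@H](c2ccc(OCc3ccccc3)cc2)CC1=O
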